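## Structural features

The target is a para-terphenyl: a fully substituted central benzene ring (ring B, numbered C1–C6 from the carbon bearing the hydroxybutanoate oxygen) is joined by single C–C bonds at C3 and C6 to two 4-hydroxyphenyl rings. The other four ring B carbons each carry an oxygen: C2 and C5 (para to each other) bear free hydroxyls, while C1 and C4 (also para) bear aryl ester oxygens, acylated by (S)-3-hydroxybutanoic acid at C1 and by 3-phenylpropanoic acid at C4. The only stereocentre is C3 of the butanoate chain; it has no stereogenic neighbour and, being β to the carbonyl, cannot epimerise by enolisation, but its oxygen can be lost by E1cB elimination to a crotonate. The fragile groups are the two aryl esters, each ortho to a free phenol (a 1,2-acyl shift would scramble the pattern, and aryl esters are easily cleaved by nucleophiles), and the para-dihydroxy pair at C2/C5, a hydroquinone that can oxidise to a quinone. Without its acyl groups ring B is centrosymmetric, so the real difficulty is not the carbon skeleton but telling four oxygens apart: two para oxygens must take two different acyl groups while the other para pair ends free. The key step uses the fact that ring B divides into a four-carbon unit C4–C3–C2–C1 (substituents O, aryl, O, O: a squarate carrying one aryl group) and a two-carbon unit C6–C5 (aryl, O: an aryl enol ether). When the ring is closed between C4 and C5, the oxygen on C4 appears as the only free phenol, that on C1 as a silyl ether and those on C2 and C5 as benzyl ethers, so each oxygen arrives already labelled.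

## Logic of the disconnections

27 to 26. The five oxygen–benzyl bonds (two on ring B, two on the outer rings, one on the side-chain carbinol) are cut first. Free phenols next to esters invite acyl migration and oxidation, so they should be unveiled only at the end. The gain is that every earlier intermediate has no hydroxyl adjacent to an ester. The demand is one neutral operation that removes three kinds of benzyl ether without touching two aryl esters or the stereocentre.

26 to 22 and 25. The acyl C–O bond of the butanoate is cut. The chiral acyl group is thus attached late, to the single free phenol of 22. This separates an achiral aromatic core from a four-carbon chiral-pool piece. The forward step must acylate a phenol flanked by a benzyloxy group and an aryl ring without eliminating the β-benzyloxy group.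

25 to 24 to 23. The acid is traced back through its ethyl ester, and the side-chain oxygen–benzyl bond is cut. The stereocentre is bought, not made. The benzyl group is chosen so that it falls in the final hydrogenolysis. The demand is benzylation under non-basic conditions and a mild saponification.

22 to 21 to 19 and 20. The oxygen–silicon bond is restored and the acyl C–O bond of the 3-phenylpropanoate is cut. In 19 exactly one oxygen is free and the silylated one lies para to it, so the first acyl group can go to one place only. The whole differentiation problem is thereby reduced to having 19. The demand is a desilylation that leaves the aryl ester alone.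

19 to 16 (key disconnection). The ring B bond between the phenol carbon and the adjacent benzyloxy-bearing carbon (C4–C5) is cut, and the phenol carbon is reconnected as a carbonyl to the silyloxy carbon, giving a four-membered ring. A hexasubstituted benzene is traded for a cyclobutenone that two carbonyl additions can assemble, and the ring-forming step needs no reagent. Which oxygen emerges free is fixed by connectivity. The demand is that the thermal opening turns the silyloxy group outward and the alkenyl group inward, and that the silyl ether survives about 110 °C.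

16 to 7 and 13. The C–C bond between the silyloxy carbon and the aryl-bearing vinyl carbon is cut, together with the oxygen–silicon bond. The ketone-like carbonyl of 7 invites 1,2-addition of a vinyl anion. The gain is two fragments, each with one aryl ring. The demands are attack at the carbonyl next to the benzyloxy-bearing carbon (not the vinylogous ester carbonyl), a β-alkoxyvinyl anion that lasts at low temperature, and silylation of a congested tertiary alkoxide.

13 to 11 to 8 and 9. The C–Br bond is cut, then the enol ether C=C bond. This leads to an aldehyde and an alkoxymethylene ylide. The demand is that HBr is lost in the direction that leaves bromine on the aryl-bearing carbon.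

7 to 3 and 4, and 3 to 1 and 2. The aryl–cyclobutene C–C bond is cut, then the two vinylogous ester C–O bonds that join the benzyloxy oxygens to the four-membered ring. The forward steps need a twofold esterification that consumes two equivalents of 2 with removal of water, mono-addition of the aryl anion, and then an acid-promoted rearrangement that expels one benzyloxy group.

## Other disconnections considered

Alternative 1: The cut is at the two ring B carbon–oxygen bonds of the esters (C1–O and C4–O). In the precursor, diketone A2, both acyl carbons are bonded directly to ring B. In the forward key step a buffered peracid adds to both ketones of A2 and ring B migrates from carbon to oxygen in each Criegee intermediate (double Baeyer–Villiger oxidation). The product, diester A1, is identical with 26 of the chosen route.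
- In favour: both ester linkages form in one operation, no doubly flanked phenol has to be acylated, the stereocentre is a spectator, and A1 is one hydrogenolysis from the target.
- Against: each carbonyl of A2 sits between a benzyloxy group and an aryl ring, so it is twisted out of conjugation and shielded from the peracid. Preference for aryl over primary alkyl migration is then not secured. Five electron-rich rings compete for the oxidant, and the β-benzyloxy ketone can eliminate.
- Against, on access to A2: the photo-Fries acyl shift (followed by O-benzylation) would start from the mixed bis-ester A3 of a symmetrical 2,5-diarylhydroquinone, which carries one acyl group of each kind on two equivalent para oxygens. The differentiation of the two para sites is therefore moved to a statistical first acylation, not solved, and radical-pair recombination is expected to give mixtures.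
- Comparison: on structure the two plans are equal in the endgame, since they meet at the same perbenzylated diester. On mechanism the alternative relies on migratory aptitude, whereas the chosen plan fixes the outcome by connectivity. On step economy the alternative is better in the ester-forming stage (one operation against steps 7, 8 and 11) but is expected to be longer before it.

Alternative 2: The cut is at two ring B bonds, C3–C4 and C6–C1, each joining an aryl-bearing carbon to an oxygen-bearing carbon. Ring B then falls into two identical three-carbon units, arylpyruvate ester A5. In the forward key step excess NaOMe effects a twofold Claisen condensation of A5, each benzylic carbon being acylated by the ester carbon of its partner. The ring closes as quinone A4.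
- In favour: the latent symmetry is used fully. One step from one simple building block sets all six ring carbons, all four oxygens and both aryl groups, without cryogenic organometallic chemistry.
- Against: A4 is centrosymmetric. Its two carbonyl oxygens are the ones that must carry the two different acyl groups. After O-benzylation of the enolic hydroxyls and reduction of the quinone they are equivalent, so the first acylation is statistical and needs separation and recycling. Aldol-type self-condensation of A5 can compete with the head-to-tail dimerisation.
- Comparison: on structure the alternative passes through a symmetrical core whose symmetry is broken by statistics, the chosen plan through an unsymmetrical core with built-in labels. On mechanism it uses enolate condensations under thermodynamic drive where the chosen plan uses a pericyclic cascade. On step economy the alternative is clearly better (about half the number of steps), it is equal in the final deprotection, and it is better in scalability. It is weaker only in the selectivity of the first acylation, which the chosen plan secures by design.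

Alternative 3: The cut is at three ring B bonds: the bond between two adjacent oxygen-bearing carbons, and the two bonds from the aryl-bearing carbons to the other pair of oxygen-bearing carbons. Ring B is divided into three alkyne units, the silicon-tethered bis(ynol ether) A7 and di-tert-butoxyethyne A8. In the forward key step CpCo(CO)2, a monovalent cobalt catalyst, couples the two tethered alkynes to a cobaltacyclopentadiene, A8 inserts, and reductive elimination gives benzodioxasilole A6.
- In favour: three ring bonds form in one catalytic step, the para relation of the aryl groups is fixed by the tether, and two protecting-group types (silylene, tert-butyl) are present.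
- Against: the oxygens come labelled in vicinal pairs, whereas in the target each vicinal pair consists of one ester and one free hydroxyl. Each pair of A6 would have to be split again, and the second ester would have to be placed para to the first with nothing in the molecule to direct it. Vicinal hydroxyl/ester intermediates would be prone to acyl migration, and tert-butyl ether cleavage needs acid in the presence of aryl esters.
- Against, on the precursors: A7 and A8 are sensitive, electron-rich alkynes (A8 loses isobutene on heating), which sits badly with the heating that CpCo(CO)2 normally needs.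
- Comparison: on structure the labels of A6 are mismatched to the target, those of the chosen plan matched. On mechanism a metal-templated cycloaddition stands against a metal-free thermal cascade. On step economy the ring-forming step of the alternative is better (three bonds, catalytic), but precursor synthesis and later differentiation are expected to cost more steps overall.

Key step: step 6

Assumption: benzyl alcohol (2), (benzyloxymethyl)triphenylphosphonium chloride (9) and 3-phenylpropanoyl chloride (20) are purchased; the alkene geometry of 11, 13 and 16 has no bearing on the ring closure, so isomer mixtures may be carried forward.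

## Steps

Step 1
Reactants: 1 squaric acid (3,4-dihydroxycyclobut-3-ene-1,2-dione); 2 benzyl alcohol
Product: 3 dibenzyl squarate [3,4-bis(benzyloxy)cyclobut-3-ene-1,2-dione]
Conditions: BnOH (3 equiv), PhMe, reflux, Dean–Stark trap
Reagents that add atoms: benzyl alcohol (the second equivalent that is incorporated; the first is reactant 2), OCc1ccccc1
Why: Fischer-type twofold esterification of a vinylogous diacid, as in the standard preparation of dialkyl squarates: each alcohol oxygen adds to a ring carbon and water is expelled, so two equivalents of benzyl alcohol end up in the product. Squaric acid is strong enough to catalyse the reaction itself, and azeotropic removal of water should drive both hydroxyls to the benzyl ester.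

Step 2
Reactants: 4 1-(benzyloxy)-4-bromobenzene; 3 dibenzyl squarate
Product: 7 3-(benzyloxy)-4-[4-(benzyloxy)phenyl]cyclobut-3-ene-1,2-dione, via aryllithium 5 (not isolated), via hydroxycyclobutenone 6 (not isolated)
Conditions: n-BuLi, THF, −78 °C; then 3, −78 °C; aq. NH4Cl; crude adduct: conc. HCl (cat.), CH2Cl2, rt
Reagents that add atoms: none
Why: Bromine–lithium exchange gives the aryllithium, which adds 1,2 to one carbonyl of the squarate; acid then ionises the tertiary carbinol and the vinylogous hemiketal collapses with loss of benzyl alcohol (the standard hydroxycyclobutenone-to-cyclobutenedione rearrangement). The racemic carbinol centre of 6 becomes sp2.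

Step 3
Reactants: 8 4-(benzyloxy)benzaldehyde; 9 (benzyloxymethyl)triphenylphosphonium chloride
Product: 11 1-(benzyloxy)-4-[2-(benzyloxy)ethenyl]benzene (E/Z mixture), via phosphorus ylide 10 (not isolated)
Conditions: KOt-Bu, THF, 0 °C; then 8, 0 °C → rt
Reagents that add atoms: none
Why: Wittig olefination with an alkoxymethylene ylide; the E/Z mixture is acceptable because the geometry is erased in step 4.

Step 4
Reactants: 11 1-(benzyloxy)-4-[2-(benzyloxy)ethenyl]benzene
Product: 13 1-(benzyloxy)-4-[2-(benzyloxy)-1-bromoethenyl]benzene, via vicinal dibromide 12 (not isolated)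
Conditions: Br2 (1.0 equiv), CH2Cl2, −78 °C; then i-Pr2NEt, −78 °C → rt
Reagents that add atoms: bromine, BrBr
Why: Bromination–dehydrobromination of an enol ether: bromine adds to the enol ether far faster than to the alkoxyarene rings, the α-bromo ether carbon ionises readily and the acidic benzylic hydrogen is removed, so bromine should remain on the aryl-bearing carbon. The isomer with bromine cis to the benzyloxy group (Z) is expected to dominate and is the preferred one for step 5.

Step 5
Reactants: 13 1-(benzyloxy)-4-[2-(benzyloxy)-1-bromoethenyl]benzene; 7 3-(benzyloxy)-4-[4-(benzyloxy)phenyl]cyclobut-3-ene-1,2-dione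
Product: 16 3-(benzyloxy)-2-[4-(benzyloxy)phenyl]-4-{2-(benzyloxy)-1-[4-(benzyloxy)phenyl]ethenyl}-4-[(tert-butyldimethylsilyl)oxy]cyclobut-2-en-1-one (racemic), via vinyllithium 14 (not isolated), via lithium alkoxide 15 (not isolated)
Conditions: t-BuLi (2 equiv), THF, −78 °C; then 7, −78 °C; then t-BuMe2SiOTf, −78 → 0 °C
Reagents that add atoms: tert-butyldimethylsilyl trifluoromethanesulfonate, CC(C)(C)[Si](C)(C)OS(=O)(=O)C(F)(F)F
Why: Bromine–lithium exchange at −78 °C gives a β-alkoxyvinyllithium held by internal O–Li coordination; it should add to the carbonyl of 7 attached to the benzyloxy-bearing carbon, because the other carbonyl is deactivated as a vinylogous ester. Silylating the tertiary alkoxide in the flask avoids handling the sensitive carbinol. The new quaternary centre forms as a racemate and is destroyed in step 6.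

Step 6
Reactants: 16 3-(benzyloxy)-2-[4-(benzyloxy)phenyl]-4-{2-(benzyloxy)-1-[4-(benzyloxy)phenyl]ethenyl}-4-[(tert-butyldimethylsilyl)oxy]cyclobut-2-en-1-one
Product: 19 3,6-bis(benzyloxy)-2,5-bis[4-(benzyloxy)phenyl]-4-[(tert-butyldimethylsilyl)oxy]phenol, via dienylketene 17 (not isolated), via cyclohexadienone 18 (not isolated)
Conditions: PhMe (degassed, 0.02 M), 110 °C, under Ar
Reagents that add atoms: none
Why: Heating should open the cyclobutenone by conrotatory 4π electrocyclic cleavage of the bond between the carbonyl carbon and the silyloxy carbon, giving dienylketene 17. The ketene carbon and the benzyloxy-bearing terminal vinyl carbon then join in a disrotatory 6π electrocyclisation to cyclohexadienone 18, which enolises to phenol 19. The closest known reaction type is the thermal ring expansion of squarate-derived 4-alkenyl-4-hydroxy- or 4-silyloxycyclobutenones to hydroquinones (Moore rearrangement). The one ring closed is the central benzene ring, by 6π electrocyclic closure with one new C–C bond, while the four-membered ring is lost. No stereocentre is created: the sp3 carbon of 18 disappears on enolisation and the racemic carbinol carbon of 16 becomes sp2. The selectivity needed is torquoselectivity in the opening: the electron-donating silyloxy group should rotate outward, which places the alkenyl group inward beside the ketene, and opening in the other sense is reversible and unproductive. Which oxygen emerges free is fixed by connectivity, since the ketene carbonyl becomes the only phenol and the silyloxy carbon lies para to it. Aromatisation should make the sequence irreversible.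

Step 7
Reactants: 19 3,6-bis(benzyloxy)-2,5-bis[4-(benzyloxy)phenyl]-4-[(tert-butyldimethylsilyl)oxy]phenol; 20 3-phenylpropanoyl chloride
Product: 21 3,6-bis(benzyloxy)-2,5-bis[4-(benzyloxy)phenyl]-4-[(tert-butyldimethylsilyl)oxy]phenyl 3-phenylpropanoate
Conditions: Et3N, DMAP (cat.), CH2Cl2, 0 °C → rt
Reagents that add atoms: none
Why: DMAP-catalysed acylation of the only free phenol by an acid chloride; silyl and benzyl ethers are inert, and there is no neighbouring free hydroxyl to which the acyl group could migrate.

Step 8
Reactants: 21 3,6-bis(benzyloxy)-2,5-bis[4-(benzyloxy)phenyl]-4-[(tert-butyldimethylsilyl)oxy]phenyl 3-phenylpropanoate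
Product: 22 3,6-bis(benzyloxy)-2,5-bis[4-(benzyloxy)phenyl]-4-hydroxyphenyl 3-phenylpropanoate
Conditions: Bu4NF, AcOH, THF, 0 °C
Reagents that add atoms: none
Why: Fluoride cleaves the aryl silyl ether; acetic acid buffers the phenoxide so that the aryl ester should be neither cleaved nor passed between molecules. The freed oxygen lies para to the ester, whose ortho neighbours are an aryl ring and a benzyl ether, so no intramolecular acyl shift is possible.

Step 9
Reactants: 23 ethyl (S)-3-hydroxybutanoate
Product: 24 ethyl (S)-3-(benzyloxy)butanoate
Conditions: BnOC(=NH)CCl3, TfOH (cat.), CH2Cl2–cyclohexane, 0 °C → rt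
Reagents that add atoms: benzyl 2,2,2-trichloroacetimidate, N=C(OCc1ccccc1)C(Cl)(Cl)Cl
Why: Acid-catalysed O-benzylation with the trichloroacetimidate avoids the basic conditions that cause retro-aldol cleavage or elimination of β-hydroxy esters; the C–O bond of the stereocentre is not broken, so the S configuration is retained.

Step 10
Reactants: 24 ethyl (S)-3-(benzyloxy)butanoate
Product: 25 (S)-3-(benzyloxy)butanoic acid
Conditions: LiOH, THF–H2O, 0 °C → rt; then aq. HCl to pH 2
Reagents that add atoms: lithium hydroxide, [Li+].[OH-]
Why: Saponification of the ethyl ester; the stereocentre is β to the carbonyl and cannot epimerise, and low temperature limits E1cB loss of benzyloxide.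

Step 11
Reactants: 22 3,6-bis(benzyloxy)-2,5-bis[4-(benzyloxy)phenyl]-4-hydroxyphenyl 3-phenylpropanoate; 25 (S)-3-(benzyloxy)butanoic acid
Product: 26 2,5-bis(benzyloxy)-3,6-bis[4-(benzyloxy)phenyl]-4-[(3-phenylpropanoyl)oxy]phenyl (3S)-3-(benzyloxy)butanoate
Conditions: DCC, DMAP (cat.), CH2Cl2, 0 °C → rt
Reagents that add atoms: none
Why: Steglich esterification; DMAP relays the acyl group to the phenol between a benzyloxy group and an aryl ring. The stereocentre is β to the activated carbonyl and is not touched.

Step 12
Reactants: 26 2,5-bis(benzyloxy)-3,6-bis[4-(benzyloxy)phenyl]-4-[(3-phenylpropanoyl)oxy]phenyl (3S)-3-(benzyloxy)butanoate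
Product: 27 2,5-dihydroxy-3,6-bis(4-hydroxyphenyl)-4-[(3-phenylpropanoyl)oxy]phenyl (3S)-3-hydroxybutanoate (target)
Conditions: H2 (1 atm), 10% Pd/C, EtOAc–THF, rt
Reagents that add atoms: none
Why: Hydrogenolysis of all five benzyl ethers under neutral conditions; aryl esters are stable to H2 over Pd/C, and the absence of base or nucleophile should suppress acyl migration to the newly freed ortho hydroxyls.

## Compound list

1 | squaric acid (3,4-dihydroxycyclobut-3-ene-1,2-dione) | O=C1C(O)=C(O)C1=O | starting material
2 | benzyl alcohol | OCc1ccccc1 | starting material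
3 | dibenzyl squarate [3,4-bis(benzyloxy)cyclobut-3-ene-1,2-dione] | O=C1C(=O)C(OCc2ccccc2)=C1OCc1ccccc1 | intermediate
4 | 1-(benzyloxy)-4-bromobenzene | Brc1ccc(OCc2ccccc2)cc1 | starting material
5 | [4-(benzyloxy)phenyl]lithium | [Li]c1ccc(OCc2ccccc2)cc1 | intermediate
6 | 2,3-bis(benzyloxy)-4-[4-(benzyloxy)phenyl]-4-hydroxycyclobut-2-en-1-one (racemic) | OC1(c2ccc(OCc3ccccc3)cc2)C(OCc2ccccc2)=C(OCc2ccccc2)C1=O | intermediate
7 | 3-(benzyloxy)-4-[4-(benzyloxy)phenyl]cyclobut-3-ene-1,2-dione | O=C1C(=O)C(c2ccc(OCc3ccccc3)cc2)=C1OCc1ccccc1 | intermediate
8 | 4-(benzyloxy)benzaldehyde | O=Cc1ccc(OCc2ccccc2)cc1 | starting material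
9 | (benzyloxymethyl)triphenylphosphonium chloride | [Cl-].c1ccc(cc1)[P+](COCc1ccccc1)(c1ccccc1)c1ccccc1 | starting material
10 | (benzyloxymethylene)triphenylphosphorane | c1ccc(cc1)P(=COCc1ccccc1)(c1ccccc1)c1ccccc1 | intermediate
11 | 1-(benzyloxy)-4-[2-(benzyloxy)ethenyl]benzene (E/Z mixture) | C(=Cc1ccc(OCc2ccccc2)cc1)OCc1ccccc1 | intermediate
12 | 1-(benzyloxy)-4-[2-(benzyloxy)-1,2-dibromoethyl]benzene (diastereomer mixture) | BrC(OCc1ccccc1)C(Br)c1ccc(OCc2ccccc2)cc1 | intermediate
13 | 1-(benzyloxy)-4-[2-(benzyloxy)-1-bromoethenyl]benzene (Z expected as major isomer, geometry not critical) | BrC(=COCc1ccccc1)c1ccc(OCc2ccccc2)cc1 | intermediate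
14 | {2-(benzyloxy)-1-[4-(benzyloxy)phenyl]ethenyl}lithium | [Li]C(=COCc1ccccc1)c1ccc(OCc2ccccc2)cc1 | intermediate
15 | lithium 2-(benzyloxy)-1-{2-(benzyloxy)-1-[4-(benzyloxy)phenyl]ethenyl}-3-[4-(benzyloxy)phenyl]-4-oxocyclobut-2-en-1-olate (racemic) | [Li+].[O-]C1(C(=COCc2ccccc2)c2ccc(OCc3ccccc3)cc2)C(OCc2ccccc2)=C(c2ccc(OCc3ccccc3)cc2)C1=O | intermediate
16 | 3-(benzyloxy)-2-[4-(benzyloxy)phenyl]-4-{2-(benzyloxy)-1-[4-(benzyloxy)phenyl]ethenyl}-4-[(tert-butyldimethylsilyl)oxy]cyclobut-2-en-1-one (racemic, alkene geometry as in 13) | O=C1C(c2ccc(OCc3ccccc3)cc2)=C(OCc2ccccc2)C1(O[Si](C)(C)C(C)(C)C)C(c1ccc(OCc2ccccc2)cc1)=COCc1ccccc1 | intermediate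
17 | (3Z)-3,6-bis(benzyloxy)-2,5-bis[4-(benzyloxy)phenyl]-4-[(tert-butyldimethylsilyl)oxy]hexa-1,3,5-trien-1-one (ketene and alkenyl termini cis across the central double bond) | O=C=C(c1ccc(OCc2ccccc2)cc1)/C(OCc1ccccc1)=C(O[Si](C)(C)C(C)(C)C)\C(c1ccc(OCc2ccccc2)cc1)=COCc1ccccc1 | intermediate
18 | 3,6-bis(benzyloxy)-2,5-bis[4-(benzyloxy)phenyl]-4-[(tert-butyldimethylsilyl)oxy]cyclohexa-2,4-dien-1-one (racemic) | O=C1C(c2ccc(OCc3ccccc3)cc2)=C(OCc2ccccc2)C(O[Si](C)(C)C(C)(C)C)=C(c2ccc(OCc3ccccc3)cc2)C1OCc1ccccc1 | intermediate
19 | 3,6-bis(benzyloxy)-2,5-bis[4-(benzyloxy)phenyl]-4-[(tert-butyldimethylsilyl)oxy]phenol | Oc1c(-c2ccc(OCc3ccccc3)cc2)c(OCc2ccccc2)c(O[Si](C)(C)C(C)(C)C)c(-c2ccc(OCc3ccccc3)cc2)c1OCc1ccccc1 | intermediate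
20 | 3-phenylpropanoyl chloride | O=C(Cl)CCc1ccccc1 | starting material
21 | 3,6-bis(benzyloxy)-2,5-bis[4-(benzyloxy)phenyl]-4-[(tert-butyldimethylsilyl)oxy]phenyl 3-phenylpropanoate | O=C(CCc1ccccc1)Oc1c(-c2ccc(OCc3ccccc3)cc2)c(OCc2ccccc2)c(O[Si](C)(C)C(C)(C)C)c(-c2ccc(OCc3ccccc3)cc2)c1OCc1ccccc1 | intermediate
22 | 3,6-bis(benzyloxy)-2,5-bis[4-(benzyloxy)phenyl]-4-hydroxyphenyl 3-phenylpropanoate | O=C(CCc1ccccc1)Oc1c(-c2ccc(OCc3ccccc3)cc2)c(OCc2ccccc2)c(O)c(-c2ccc(OCc3ccccc3)cc2)c1OCc1ccccc1 | intermediate
23 | ethyl (S)-3-hydroxybutanoate | C[C@H](O)CC(=O)OCC | starting material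
24 | ethyl (S)-3-(benzyloxy)butanoate | C[C@H](OCc1ccccc1)CC(=O)OCC | intermediate
25 | (S)-3-(benzyloxy)butanoic acid | C[C@H](OCc1ccccc1)CC(=O)O | intermediate
26 | 2,5-bis(benzyloxy)-3,6-bis[4-(benzyloxy)phenyl]-4-[(3-phenylpropanoyl)oxy]phenyl (3S)-3-(benzyloxy)butanoate | C[C@H](OCc1ccccc1)CC(=O)Oc1c(OCc2ccccc2)c(-c2ccc(OCc3ccccc3)cc2)c(OC(=O)CCc2ccccc2)c(OCc2ccccc2)c1-c1ccc(OCc2ccccc2)cc1 | intermediate
27 | 2,5-dihydroxy-3,6-bis(4-hydroxyphenyl)-4-[(3-phenylpropanoyl)oxy]phenyl (3S)-3-hydroxybutanoate | C[C@H](O)CC(=O)Oc1c(O)c(-c2ccc(O)cc2)c(OC(=O)CCc2ccccc2)c(O)c1-c1ccc(O)cc1 | target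

## Step count and least certain steps

Total step count: 12. Longest linear sequence: 8 steps (1, 2, 5, 6, 7, 8, 11, 12; the branch 3, 4, 5 onward is of equal length).

Step 6 (key step). Closure may go through the wrong terminus. The nucleophilic carbon of the enol ether is the aryl-bearing one, so a polar five-membered closure onto the ketene, or an intramolecular [2+2] addition, may compete with the 6π closure at the benzyloxy-bearing carbon. Inward rotation of the silyloxy group followed by silyl transfer to the ketene is a second diversion, and air oxidation of the electron-rich phenol a third. The fallback gives up ring construction: ring B is bought, the aryl groups come by cross-coupling, and the two para oxygens are told apart statistically. It sets out from 4. Bromine–lithium exchange (through 5), B(Oi-Pr)3 and aqueous HCl should give [4-(benzyloxy)phenyl]boronic acid F1. Purchased bromanilic acid (2,5-dibromo-3,6-dihydroxy-1,4-benzoquinone) is O-benzylated with BnBr and Ag2O to 2,5-bis(benzyloxy)-3,6-dibromocyclohexa-2,5-diene-1,4-dione F2. Twofold Suzuki–Miyaura coupling of F2 with F1 (Pd(PPh3)4, a zerovalent palladium complex, K2CO3, dioxane–water) should give 2,5-bis(benzyloxy)-3,6-bis[4-(benzyloxy)phenyl]cyclohexa-2,5-diene-1,4-dione F3. Na2S2O4 reduces it to 2,5-bis(benzyloxy)-3,6-bis[4-(benzyloxy)phenyl]benzene-1,4-diol F4. Acylation of F4 with one equivalent of 20 (Et3N, DMAP), with separation from diester and recycling of recovered diol, comes back to the route at 22.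

Step 5. Lithium benzyloxide may be lost from the vinyllithium by β-elimination if the temperature rises. t-BuLi may deprotonate a benzylic CH2 in competition with the exchange. Silylation of the congested tertiary alkoxide may be incomplete, followed by ring fragmentation on work-up. The fallback changes both the organometallic and the order of events. It sets out from 13, which is converted by direct magnesium insertion (Mg, LiCl, THF, 0 °C) into {2-(benzyloxy)-1-[4-(benzyloxy)phenyl]ethenyl}magnesium bromide F5, a less basic reagent that is less prone to β-elimination. Addition of F5 to 7 and work-up with NH4Cl should give 3-(benzyloxy)-4-{2-(benzyloxy)-1-[4-(benzyloxy)phenyl]ethenyl}-2-[4-(benzyloxy)phenyl]-4-hydroxycyclobut-2-en-1-one F6, which is isolated. Separate silylation of F6 with t-BuMe2SiOTf and 2,6-lutidine in CH2Cl2 comes back to the route at 16.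

Step 11. Acyl transfer to the doubly ortho-substituted phenol may be slow, allowing the O-acylisourea to rearrange to an unreactive N-acylurea. The activated β-benzyloxy acyl species may also lose benzyl alcohol by E1cB elimination. The fallback sets the stereocentre by catalyst control and no longer takes it from the chiral pool. It sets out from 22, which is heated with 2,2,6-trimethyl-4H-1,3-dioxin-4-one in PhMe at 110 °C; the acetylketene released should acylate the hindered phenol to 2,5-bis(benzyloxy)-3,6-bis[4-(benzyloxy)phenyl]-4-[(3-phenylpropanoyl)oxy]phenyl 3-oxobutanoate F7. Noyori asymmetric hydrogenation of the ketone (RuCl2[(S)-BINAP], a divalent ruthenium catalyst, H2, EtOH–CH2Cl2) should give 2,5-bis(benzyloxy)-3,6-bis[4-(benzyloxy)phenyl]-4-[(3-phenylpropanoyl)oxy]phenyl (3S)-3-hydroxybutanoate F8. Hydrogenolysis of F8 under the conditions of step 12 comes back to the route at 27.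

Step 12. Debenzylation of the hindered ring B ethers may be incomplete because of poor solubility or catalyst poisoning. An acyl group may migrate from an ester oxygen to the newly freed ortho hydroxyl. The hydroquinone product may oxidise in air. The fallback replaces hydrogenolysis by Lewis-acid dealkylation. It sets out from 26, which is treated with BCl3 and pentamethylbenzene (cation scavenger) in CH2Cl2 at −78 °C, followed by a methanol quench, and arrives directly at 27; no new compound is made.

## Further compounds

F1 | step 6 | [4-(benzyloxy)phenyl]boronic acid | OB(O)c1ccc(OCc2ccccc2)cc1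
F2 | step 6 | 2,5-bis(benzyloxy)-3,6-dibromocyclohexa-2,5-diene-1,4-dione | O=C1C(Br)=C(OCc2ccccc2)C(=O)C(Br)=C1OCc1ccccc1
F3 | step 6 | 2,5-bis(benzyloxy)-3,6-bis[4-(benzyloxy)phenyl]cyclohexa-2,5-diene-1,4-dione | O=C1C(c2ccc(OCc3ccccc3)cc2)=C(OCc2ccccc2)C(=O)C(c2ccc(OCc3ccccc3)cc2)=C1OCc1ccccc1
F4 | step 6 | 2,5-bis(benzyloxy)-3,6-bis[4-(benzyloxy)phenyl]benzene-1,4-diol | Oc1c(-c2ccc(OCc3ccccc3)cc2)c(OCc2ccccc2)c(O)c(-c2ccc(OCc3ccccc3)cc2)c1OCc1ccccc1
F5 | step 5 | {2-(benzyloxy)-1-[4-(benzyloxy)phenyl]ethenyl}magnesium bromide | Br[Mg]C(=COCc1ccccc1)c1ccc(OCc2ccccc2)cc1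
F6 | step 5 | 3-(benzyloxy)-4-{2-(benzyloxy)-1-[4-(benzyloxy)phenyl]ethenyl}-2-[4-(benzyloxy)phenyl]-4-hydroxycyclobut-2-en-1-one (racemic) | O=C1C(c2ccc(OCc3ccccc3)cc2)=C(OCc2ccccc2)C1(O)C(c1ccc(OCc2ccccc2)cc1)=COCc1ccccc1
F7 | step 11 | 2,5-bis(benzyloxy)-3,6-bis[4-(benzyloxy)phenyl]-4-[(3-phenylpropanoyl)oxy]phenyl 3-oxobutanoate | CC(=O)CC(=O)Oc1c(OCc2ccccc2)c(-c2ccc(OCc3ccccc3)cc2)c(OC(=O)CCc2ccccc2)c(OCc2ccccc2)c1-c1ccc(OCc2ccccc2)cc1
F8 | step 11 | 2,5-bis(benzyloxy)-3,6-bis[4-(benzyloxy)phenyl]-4-[(3-phenylpropanoyl)oxy]phenyl (3S)-3-hydroxybutanoate | C[C@H](O)CC(=O)Oc1c(OCc2ccccc2)c(-c2ccc(OCc3ccccc3)cc2)c(OC(=O)CCc2ccccc2)c(OCc2ccccc2)c1-c1ccc(OCc2ccccc2)cc1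
F0 | step 12 | none | none
A1 | alternative 1 | 2,5-bis(benzyloxy)-3,6-bis[4-(benzyloxy)phenyl]-4-[(3-phenylpropanoyl)oxy]phenyl (S)-3-(benzyloxy)butanoate | C[C@H](OCc1ccccc1)CC(=O)Oc1c(OCc2ccccc2)c(-c2ccc(OCc3ccccc3)cc2)c(OC(=O)CCc2ccccc2)c(OCc2ccccc2)c1-c1ccc(OCc2ccccc2)cc1
A2 | alternative 1 | (3S)-3-(benzyloxy)-1-{2,5-bis(benzyloxy)-3,6-bis[4-(benzyloxy)phenyl]-4-(3-phenylpropanoyl)phenyl}butan-1-one | C[C@H](OCc1ccccc1)CC(=O)c1c(OCc2ccccc2)c(-c2ccc(OCc3ccccc3)cc2)c(C(=O)CCc2ccccc2)c(OCc2ccccc2)c1-c1ccc(OCc2ccccc2)cc1
A3 | alternative 1 | 2,5-bis[4-(benzyloxy)phenyl]-4-[(3-phenylpropanoyl)oxy]phenyl (3S)-3-(benzyloxy)butanoate | C[C@H](OCc1ccccc1)CC(=O)Oc1cc(-c2ccc(OCc3ccccc3)cc2)c(OC(=O)CCc2ccccc2)cc1-c1ccc(OCc2ccccc2)cc1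
A4 | alternative 2 | 2,5-dihydroxy-3,6-bis[4-(benzyloxy)phenyl]cyclohexa-2,5-diene-1,4-dione | O=C1C(O)=C(c2ccc(OCc3ccccc3)cc2)C(=O)C(O)=C1c1ccc(OCc2ccccc2)cc1
A5 | alternative 2 | methyl 3-[4-(benzyloxy)phenyl]-2-oxopropanoate | COC(=O)C(=O)Cc1ccc(OCc2ccccc2)cc1
A6 | alternative 3 | 4,7-bis[4-(benzyloxy)phenyl]-5,6-di-tert-butoxy-2,2-di(propan-2-yl)-1,3,2-benzodioxasilole | CC(C)[Si]1(C(C)C)Oc2c(O1)c(-c1ccc(OCc3ccccc3)cc1)c(OC(C)(C)C)c(OC(C)(C)C)c2-c1ccc(OCc2ccccc2)cc1
A7 | alternative 3 | bis({[4-(benzyloxy)phenyl]ethynyl}oxy)di(propan-2-yl)silane | CC(C)[Si](OC#Cc1ccc(OCc2ccccc2)cc1)(OC#Cc1ccc(OCc2ccccc2)cc1)C(C)C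
A8 | alternative 3 | di-tert-butoxyethyne | CC(C)(C)OC#COC(C)(C)C
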